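Per hour is the unit of this reckoning: each step is a first-order constant with the partner concentration folded in (pseudo-first-order).

| flask | starting material | partner | remark | time |
|---|---|---|---|---|
| north-east | 0.17 M | 0.375 M | run made earlier |  |
| south-east | 0.50 M | 0.375 M | run made earlier |  |
| grey | 0.25 M | 0.375 M |  | 8.0 h |
| green | 0.25 M | 0.625 M |  | 8.0 h |
| teal | 0.25 M | 0.750 M |  | 8.0 h |

| run | time / h | triple product / % | mono adduct / % | starting material / % |
|---|---|---|---|---|
| north-east | 0.250 | 0.8 | 21.0 | 74.3 |
| north-east | 0.667 | 0 | 27.4 | 56.7 |
| north-east | 1.33 | 1.2 | 30.7 | 44.2 |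
| north-east | 2.00 | 1.9 | 32.1 | 36.6 |
| north-east | 3.00 | 1.5 | 32.6 | 29.2 |
| south-east | 0.500 | 0.5 | 21.6 | 61.1 |
| south-east | 1.00 | 0 | 24.7 | 49.7 |
| south-east | 1.50 | 1.5 | 25.2 | 45.3 |
| south-east | 2.50 | 1.6 | 26.3 | 39.5 |
| south-east | 3.00 | 1.5 | 26.6 | 37.5 |

(readings scatter by 0.5 percentage points)

1. amount of triple product at the end, in percent of the starting material charged, for each flask in turn (grey, green, teal)

1. In the north-east run, starting material falls at 1.19 h⁻¹ up to the first reading, but at 0.226 h⁻¹ between the last two, far slower. The starting material lost by then is 0.120 M against 0.375 M of partner charged, so we suppose that the acting partner is a small, fixed share of the charge.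

2. Triple product needs two further partners after mono adduct. Two equal steps in series give triple product over mono adduct as (κt)²/2, with κ the constant of each step and t the time. The north-east run at 3.00 h then gives κ = 0.101 h⁻¹.

3. We take κ proportional to the partner charge, so at 8.0 h, κt is 0.808 in grey, 1.35 in green and 1.62 in teal. The ratio of step 2 asks for no small κt, so if we assume that mono adduct stands alike in grey, green and teal, triple product follows κ², which is the square of the partner charge. This gives our square-law gain, the squared ratio of partner charges from grey to green: 2.78.

4. The same square in time would put grey at 10.7%. This is the weak link: the north-east run reads 1.9% then 1.5%, and the south-east run 1.6% then 1.5%, with no such rise beyond the scatter of 0.5 percentage points.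

5. We reforge that link with the first power of time, starting from the 1.5% that both runs read at 3.00 h. Grey comes to 4.00%, green to 11.1% and teal to 16.0%. The square in charge stays an assumption, since both runs used one partner charge.

The forecast says 2.3%, 5% and 6.5%, holding that “the last step is roughly a dozen times slower than the earlier ones”. Our teal value is higher.

The flasks give 3.42% for grey, 9.79% for green and 13.2% for teal, under these steps:

    starting material + partner → mono adduct + by-product (k = 0.00114 M⁻¹ s⁻¹)
    partner + mono adduct → bis adduct + by-product (k = 6.09 × 10⁻⁴ M⁻¹ s⁻¹)
    partner + bis adduct → triple product + by-product (k = 0.00264 M⁻¹ s⁻¹)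
    partner + triple product → tetra adduct + by-product (k = 5.53 × 10⁻⁴ M⁻¹ s⁻¹)
    starting material + by-product → side product (k = 0.00196 M⁻¹ s⁻¹)
    partner ⇌ dormant form (K = 20.0, k = 8.22 × 10⁻⁴ s⁻¹)

At 8.00 h, partner stands at 2.71% of its own charge in grey and 2.84% in teal, beside 0.233 M and 0.482 M of dormant form. The gain of 2.78 on grey's 3.42% gives 9.51%, and green holds 9.79%. Carried on by the squared charges to teal, the same value gives 13.7%, and teal holds 13.2%.

(The numbers in the tables are simulated with made-up constants; the scatter is artificial.)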